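## Retrosynthetic overview

- Target 26 ⇒ dienyne lactone 24 by nickel-catalysed syn addition of H and CH2OH across the alkyne; 24 ⇒ terminal alkyne 20 + (Z)-bromomethylene butenolide 23 (Sonogashira).
- 20 ⇒ allylic bromide 16 + lithiated 1-(trimethylsilyl)propyne; 16 ⇒ ethyl drim-8-en-11-oate 14.
- The plan rests on ring B (C5–C10, drimane numbering), which holds a tetrasubstituted C8=C9 alkene with the methyl on C8 and C11 on C9. Hence 14 ⇒ ring A keto phosphonoacetate 13, cutting C8=C9 into a C8 methyl ketone and a C9 phosphonate carbon.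
- 13 ⇒ (S)-α-ionone 1: C5 is the ionone stereocentre, and C10 is set by Johnson–Claisen transfer from the trans allylic alcohol 6.
- Ring order: ring A (present in 1), ring B (step 9), butenolide ring (steps 14–15, attached in step 16).

Key step: step 9

Assumption: (S)-(−)-α-ionone is taken as available in high enantiomeric purity (purchased, or from resolution of the racemate); its stereocentre becomes C5 and controls C10.

## Route

Step 1
Reactants: 1 (S)-α-ionone
Product: 3 (S)-7,8-dihydro-α-ionone, via triethylsilyl enol ether 2 (not isolated)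
Conditions: Et3SiH, RhCl(PPh3)3 (cat.), PhMe, 50 °C; then K2CO3, MeOH, rt
Reagents that add atoms: none
Why: Rhodium-catalysed 1,4-hydrosilylation of the enone with a monohydrosilane (conjugate reduction) gives the silyl enol ether, whose methanolysis should release the saturated methyl ketone while the hindered trisubstituted ring alkene and the allylic stereocentre stay untouched.

Step 2
Reactants: 3 (S)-7,8-dihydro-α-ionone
Product: 4 2-methyl-2-{2-[(1S)-2,6,6-trimethylcyclohex-2-en-1-yl]ethyl}-1,3-dioxolane
Conditions: ethylene glycol, PPTS (cat.), PhH, reflux, Dean–Stark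
Reagents that add atoms: ethylene glycol, OCCO
Why: Acid-catalysed ketalisation with azeotropic removal of water masks the methyl ketone against the later hydride, enolate and carbanion steps, the mild acid leaving the ring alkene in place.

Step 3
Reactants: 4 dioxolane of dihydro-α-ionone
Product: 5 (4S)-3,5,5-trimethyl-4-[2-(2-methyl-1,3-dioxolan-2-yl)ethyl]cyclohex-2-en-1-one
Conditions: Rh2(cap)4 (cat., cap = caprolactamate), t-BuOOH, K2CO3, CH2Cl2, rt
Reagents that add atoms: tert-butyl hydroperoxide, CC(C)(C)OO
Why: Dirhodium-catalysed allylic C–H oxidation with tert-butyl hydroperoxide should attack the ring methylene next to the trisubstituted alkene rather than the shielded tertiary allylic C–H, as in the oxidation of α-ionone derivatives to their 3-oxo compounds, and gives the conjugated enone.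

Step 4
Reactants: 5 ring enone
Product: 6 (1S,4S)-3,5,5-trimethyl-4-[2-(2-methyl-1,3-dioxolan-2-yl)ethyl]cyclohex-2-en-1-ol (hydroxyl trans to the side chain)
Conditions: (R)-2-methyl-CBS-oxazaborolidine (cat.), BH3·SMe2, THF, −30 °C; MeOH quench
Reagents that add atoms: none
Why: Corey–Bakshi–Shibata reduction, in which the (R)-oxazaborolidine treats the alkenyl arm as the large group and should deliver hydride to the carbonyl face on the side of the C4 chain, setting the (1S) carbinol with OH trans to that chain; this is also the face remote from the axial methyl of the gem-dimethyl carbon, so catalyst and substrate are expected to be matched.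

Step 5
Reactants: 6 trans allylic alcohol; 7 triethyl orthoacetate
Product: 9 ethyl 2-[(1S,6S)-1,5,5-trimethyl-6-[2-(2-methyl-1,3-dioxolan-2-yl)ethyl]cyclohex-2-en-1-yl]acetate, via mixed ketene acetal 8 (not isolated)
Conditions: MeC(OEt)3 (excess), EtCO2H (cat.), 140 °C, EtOH distilled off
Reagents that add atoms: none
Why: Johnson–Claisen rearrangement, in which the [3,3] shift of the mixed ketene acetal moves the acetate carbon suprafacially from the carbinol oxygen to the methyl-bearing alkene carbon, so the new quaternary centre (C10) carries CH2CO2Et on the face of the former C–O bond, trans to the side chain on the neighbouring carbon (C5).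

Step 6
Reactants: 9 unsaturated Claisen ester
Product: 10 ethyl 2-[(1R,2S)-1,3,3-trimethyl-2-[2-(2-methyl-1,3-dioxolan-2-yl)ethyl]cyclohexyl]acetate
Conditions: H2 (1 atm), Pd/C, EtOAc, rt
Reagents that add atoms: none
Why: Heterogeneous catalytic hydrogenation saturates the cis-disubstituted ring alkene; ester and dioxolane are inert and no stereocentre is formed (the descriptor at the quaternary carbon changes only through ligand priorities).

Step 7
Reactants: 10 saturated ketal ester
Product: 12 ethyl 2-(diethoxyphosphoryl)-2-[(1S,2S)-1,3,3-trimethyl-2-[2-(2-methyl-1,3-dioxolan-2-yl)ethyl]cyclohexyl]acetate (epimer mixture at the phosphonate carbon), via phosphonite 11 (not isolated)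
Conditions: LDA, THF, −78 °C; ClP(OEt)2, −78 to 0 °C; then 30% H2O2, 0 °C
Reagents that add atoms: diethyl chlorophosphite, CCOP(Cl)OCC; hydrogen peroxide, OO
Why: C-phosphinylation of the ester lithium enolate with the trivalent phosphorus chloride followed by oxidation to the phosphonate is an established route to α-phosphono esters that avoids O-phosphorylation, and the C9 centre so formed is removed again in step 9.

Step 8
Reactants: 12 ketal phosphonoacetate
Product: 13 ethyl 2-(diethoxyphosphoryl)-2-[(1S,2S)-1,3,3-trimethyl-2-(3-oxobutyl)cyclohexyl]acetate (ring A keto phosphonoacetate)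
Conditions: 1 M HCl, THF, rt
Reagents that add atoms: water, O
Why: Acid-catalysed ketal hydrolysis frees the C8 methyl ketone under conditions that leave the ethyl ester and the phosphonate esters intact.

Step 9
Reactants: 13 ring A keto phosphonoacetate
Product: 14 ethyl drim-8-en-11-oate, ethyl (4aS,8aS)-2,5,5,8a-tetramethyl-3,4,4a,5,6,7,8,8a-octahydronaphthalene-1-carboxylate
Conditions: NaH, THF, 0 °C to reflux
Reagents that add atoms: none
Why: Intramolecular Horner–Wadsworth–Emmons olefination: NaH removes the C9–H flanked by ester and phosphonate, the stabilised carbanion adds to the C8 methyl ketone, and the resulting β-alkoxide closes to an oxaphosphetane that collapses with loss of diethyl phosphate to the C8=C9 alkene. The closest known reaction type is the intramolecular HWE closure of keto phosphonoacetates to tetrasubstituted cyclohexene carboxylates. Ring B closes in a 6-exo-trig mode, C9 attacking the carbonyl carbon C8 with the oxygen outside the new ring. No stereocentre is formed, and C5 and C10, both remote from any acidic position, are carried through unchanged, so the trans ring fusion is the one fixed in steps 4 and 5. The step needs carbanion formation at C9 rather than ketone enolisation, which the much higher acidity of the phosphonoacetate C–H secures, and the alkene can only arise between the former carbanion and carbonyl carbons. The crowding at C9 next to the quaternary C10 is offset by the intramolecular six-membered transition state and by heating.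

Step 10
Reactants: 14 ethyl drim-8-en-11-oate
Product: 15 drim-8-en-11-ol, [(4aS,8aS)-2,5,5,8a-tetramethyl-3,4,4a,5,6,7,8,8a-octahydronaphthalen-1-yl]methanol
Conditions: LiAlH4, Et2O, 0 °C to rt
Reagents that add atoms: none
Why: Hydride reduction of the conjugated ester goes by 1,2-addition to the primary allylic alcohol, the tetrasubstituted alkene being too hindered and electron-rich for conjugate reduction.

Step 11
Reactants: 15 drim-8-en-11-ol
Product: 16 11-bromodrim-8-ene, (4aS,8aS)-4-(bromomethyl)-3,4a,8,8-tetramethyl-1,2,4a,5,6,7,8,8a-octahydronaphthalene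
Conditions: CBr4, PPh3, CH2Cl2, 0 °C; used without storage
Reagents that add atoms: carbon tetrabromide, BrC(Br)(Br)Br
Why: Appel bromination under neutral conditions converts the primary allylic alcohol into the bromide, and the primary bromide with the tetrasubstituted ring alkene is the favoured allylic isomer.

Step 12
Reactants: 16 11-bromodrim-8-ene; 17 1-(trimethylsilyl)propyne
Product: 19 trimethyl{4-[(4aS,8aS)-2,5,5,8a-tetramethyl-3,4,4a,5,6,7,8,8a-octahydronaphthalen-1-yl]but-1-yn-1-yl}silane, via 3-lithio-1-(trimethylsilyl)propyne 18 (not isolated)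
Conditions: 17, n-BuLi, THF, −78 to −20 °C; then 16, −78 to 0 °C
Reagents that add atoms: none
Why: Propargylation, in which the lithiated silylpropyne reacts at its propargylic carbon (the silyl group suppresses allenyl coupling) by SN2 displacement at the unhindered primary allylic carbon C11 rather than at the fully substituted C8.

Step 13
Reactants: 19 silylalkyne
Product: 20 4-[(4aS,8aS)-2,5,5,8a-tetramethyl-3,4,4a,5,6,7,8,8a-octahydronaphthalen-1-yl]but-1-yne
Conditions: K2CO3, MeOH, rt
Reagents that add atoms: none
Why: Base-mediated protodesilylation of the alkynylsilane in methanol frees the terminal alkyne without affecting the ring alkene.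

Step 14
Reactants: 21 3-methyl-4-oxopentanoic acid (racemic)
Product: 22 3,5-dibromo-3-methyl-4-oxopentanoic acid (racemic)
Conditions: Br2 (2 equiv), CHCl3, HBr (cat.), 0 °C to rt
Reagents that add atoms: bromine, BrBr
Why: Acid-catalysed α-bromination of the ketone through its enols, in which the more substituted C3 enol reacts first and the second bromine can then enter only at the C5 methyl, parallel to the dibromination of levulinic acid.

Step 15
Reactants: 22 dibromo keto acid
Product: 23 (Z)-5-(bromomethylene)-4-methylfuran-2(5H)-one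
Conditions: conc. H2SO4, 100 °C, short time; poured on ice
Reagents that add atoms: none
Why: Acid-mediated enol-lactonisation of the 4-oxo acid with loss of water and of HBr across C2–C3 (the sulfuric acid cyclisation used for dibromolevulinic acids) should give the bromomethylene butenolide, the Z geometry with bromine beside the ring oxygen and away from the C4 methyl being the favoured one under the equilibrating conditions.

Step 16
Reactants: 20 terminal alkyne; 23 (Z)-bromomethylene butenolide
Product: 24 (5Z)-4-methyl-5-{5-[(4aS,8aS)-2,5,5,8a-tetramethyl-3,4,4a,5,6,7,8,8a-octahydronaphthalen-1-yl]pent-2-yn-1-ylidene}furan-2(5H)-one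
Conditions: PdCl2(PPh3)2 (cat.), CuI (cat.), i-Pr2NEt, THF, rt, degassed
Reagents that add atoms: none
Why: Sonogashira coupling of the terminal alkyne with the alkenyl bromide retains the Z geometry through oxidative addition and reductive elimination, and the hindered amine limits conjugate addition to the butenolide.

Step 17
Reactants: 24 dienyne lactone; 25 formaldehyde (as paraformaldehyde)
Product: 26 (5Z)-5-{(2E)-3-(hydroxymethyl)-5-[(4aS,8aS)-2,5,5,8a-tetramethyl-3,4,4a,5,6,7,8,8a-octahydronaphthalen-1-yl]pent-2-en-1-ylidene}-4-methylfuran-2(5H)-one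
Conditions: Ni(cod)2 (cat.), tricyclopentylphosphine (cat.), Et3B, (CH2O)n, EtOAc, rt to 45 °C; aq. NH4Cl
Reagents that add atoms: none
Why: Nickel-catalysed reductive coupling of an alkyne with an aldehyde in its 1,3-enyne form, in which zerovalent nickel joins alkyne and formaldehyde by oxidative cyclisation with C–C formation at the alkyne carbon remote from the conjugated ylidene alkene, and ethyl transfer from boron, β-hydride elimination and C–H reductive elimination place H cis to the new CH2OH, which gives the E alkene with the hydroxymethyl group on the carbon bearing the CH2CH2 tether.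

## Compound list

1 | (S)-α-ionone, (3E)-4-[(1S)-2,6,6-trimethylcyclohex-2-en-1-yl]but-3-en-2-one | CC(=O)/C=C/[C@@H]1C(C)=CCCC1(C)C | starting material
2 | triethylsilyl enol ether of 3 (E/Z mixture at the enol ether) | CC(O[Si](CC)(CC)CC)=CC[C@@H]1C(C)=CCCC1(C)C | intermediate
3 | (S)-7,8-dihydro-α-ionone, 4-[(1S)-2,6,6-trimethylcyclohex-2-en-1-yl]butan-2-one | CC(=O)CC[C@@H]1C(C)=CCCC1(C)C | intermediate
4 | 2-methyl-2-{2-[(1S)-2,6,6-trimethylcyclohex-2-en-1-yl]ethyl}-1,3-dioxolane | CC1(CC[C@@H]2C(C)=CCCC2(C)C)OCCO1 | intermediate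
5 | (4S)-3,5,5-trimethyl-4-[2-(2-methyl-1,3-dioxolan-2-yl)ethyl]cyclohex-2-en-1-one | CC1(CC[C@@H]2C(C)=CC(=O)CC2(C)C)OCCO1 | intermediate
6 | (1S,4S)-3,5,5-trimethyl-4-[2-(2-methyl-1,3-dioxolan-2-yl)ethyl]cyclohex-2-en-1-ol (OH trans to the chain) | CC1(CC[C@@H]2C(C)=C[C@@H](O)CC2(C)C)OCCO1 | intermediate
7 | triethyl orthoacetate | CC(OCC)(OCC)OCC | starting material
8 | mixed ketene acetal of 6, 1-ethoxyvinyl ether of the (1S,4S) alcohol | CC1(CC[C@@H]2C(C)=C[C@@H](OC(=C)OCC)CC2(C)C)OCCO1 | intermediate
9 | ethyl 2-[(1S,6S)-1,5,5-trimethyl-6-[2-(2-methyl-1,3-dioxolan-2-yl)ethyl]cyclohex-2-en-1-yl]acetate | CCOC(=O)C[C@@]1(C)C=CCC(C)(C)[C@@H]1CCC2(C)OCCO2 | intermediate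
10 | ethyl 2-[(1R,2S)-1,3,3-trimethyl-2-[2-(2-methyl-1,3-dioxolan-2-yl)ethyl]cyclohexyl]acetate | CCOC(=O)C[C@@]1(C)CCCC(C)(C)[C@@H]1CCC2(C)OCCO2 | intermediate
11 | ethyl 2-(diethoxyphosphanyl)-2-[(1S,2S)-1,3,3-trimethyl-2-[2-(2-methyl-1,3-dioxolan-2-yl)ethyl]cyclohexyl]acetate (phosphonite, epimer mixture) | CCOC(=O)C(P(OCC)OCC)[C@@]1(C)CCCC(C)(C)[C@@H]1CCC2(C)OCCO2 | intermediate
12 | ethyl 2-(diethoxyphosphoryl)-2-[(1S,2S)-1,3,3-trimethyl-2-[2-(2-methyl-1,3-dioxolan-2-yl)ethyl]cyclohexyl]acetate (epimer mixture) | CCOC(=O)C(P(=O)(OCC)OCC)[C@@]1(C)CCCC(C)(C)[C@@H]1CCC2(C)OCCO2 | intermediate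
13 | ethyl 2-(diethoxyphosphoryl)-2-[(1S,2S)-1,3,3-trimethyl-2-(3-oxobutyl)cyclohexyl]acetate (epimer mixture) | CCOC(=O)C(P(=O)(OCC)OCC)[C@@]1(C)CCCC(C)(C)[C@@H]1CCC(C)=O | intermediate
14 | ethyl drim-8-en-11-oate, ethyl (4aS,8aS)-2,5,5,8a-tetramethyl-3,4,4a,5,6,7,8,8a-octahydronaphthalene-1-carboxylate | CCOC(=O)C1=C(C)CC[C@H]2C(C)(C)CCC[C@]12C | intermediate
15 | drim-8-en-11-ol | OCC1=C(C)CC[C@H]2C(C)(C)CCC[C@]12C | intermediate
16 | 11-bromodrim-8-ene | BrCC1=C(C)CC[C@H]2C(C)(C)CCC[C@]12C | intermediate
17 | 1-(trimethylsilyl)propyne | CC#C[Si](C)(C)C | starting material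
18 | 3-lithio-1-(trimethylsilyl)propyne | [Li]CC#C[Si](C)(C)C | intermediate
19 | trimethyl{4-[(4aS,8aS)-2,5,5,8a-tetramethyl-3,4,4a,5,6,7,8,8a-octahydronaphthalen-1-yl]but-1-yn-1-yl}silane | C[Si](C)(C)C#CCCC1=C(C)CC[C@H]2C(C)(C)CCC[C@]12C | intermediate
20 | 4-[(4aS,8aS)-2,5,5,8a-tetramethyl-3,4,4a,5,6,7,8,8a-octahydronaphthalen-1-yl]but-1-yne | C#CCCC1=C(C)CC[C@H]2C(C)(C)CCC[C@]12C | intermediate
21 | 3-methyl-4-oxopentanoic acid (racemic) | CC(=O)C(C)CC(=O)O | starting material
22 | 3,5-dibromo-3-methyl-4-oxopentanoic acid (racemic) | BrCC(=O)C(C)(Br)CC(=O)O | intermediate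
23 | (Z)-5-(bromomethylene)-4-methylfuran-2(5H)-one | CC1=CC(=O)O/C1=C\Br | intermediate
24 | (5Z)-4-methyl-5-{5-[(4aS,8aS)-2,5,5,8a-tetramethyl-3,4,4a,5,6,7,8,8a-octahydronaphthalen-1-yl]pent-2-yn-1-ylidene}furan-2(5H)-one | CC1=CC(=O)O/C1=C\C#CCCC1=C(C)CC[C@H]2C(C)(C)CCC[C@]12C | intermediate
25 | formaldehyde (used as paraformaldehyde) | C=O | starting material
26 | CNP0288110.2, (5Z)-5-{(2E)-3-(hydroxymethyl)-5-[(4aS,8aS)-2,5,5,8a-tetramethyl-3,4,4a,5,6,7,8,8a-octahydronaphthalen-1-yl]pent-2-en-1-ylidene}-4-methylfuran-2(5H)-one | CC1=CC(=O)O/C1=C\C=C(\CO)CCC1=C(C)CC[C@H]2C(C)(C)CCC[C@]12C | target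

## Step count and risks

Total step count: 17. Longest linear sequence: 15 steps (steps 1–13, 16 and 17); steps 14–15 form the two-step butenolide branch.

The three steps most likely to fail:

1. Step 17. The zerovalent nickel catalyst may be diverted by the unsaturated lactone (competing oxidative cyclisation at the butenolide or insertion into its enol ester C–O bond). Regiocontrol of the alkyne–formaldehyde cyclisation may also erode, placing the hydroxymethyl group on the wrong alkyne carbon. The fallback sets out from silylalkyne 19 and comes back to the route at target 26. It moves the hydroxymethylation ahead of the lactone and builds the butenolide last.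
   - Nickel-catalysed reductive coupling of 19 with paraformaldehyde (Ni(cod)2, PBu3, Et3B), in which the silyl group directs C–C formation to the alkyl-bearing alkyne carbon, should give (E)-2-[2-(drim-8-en-9-yl)ethyl]-3-(trimethylsilyl)prop-2-en-1-ol F1.
   - Iododesilylation with retention (N-iodosuccinimide, hexafluoroisopropanol, 0 °C; the alcohol silylated first if iodoetherification onto the ring alkene intervenes) gives the vinyl iodide F2.
   - Sonogashira coupling with ethynyltrimethylsilane gives the silyl enyne F3, and K2CO3 in MeOH gives the terminal enyne F4.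
   - Tandem Sonogashira coupling and 5-exo-dig lactonisation of F4 with (Z)-3-iodobut-2-enoic acid F5 (from but-2-ynoic acid, NaI, AcOH, 110 °C) passes through the dienynoic acid F6 (Pd(PPh3)4, CuI, Et3N, MeCN; AgNO3 if closure is incomplete). Anti addition of carboxylate and proton across the alkyne places the chain beside the ring oxygen and gives 26.

2. Step 9. Addition of the crowded C9 carbanion (next to the quaternary C10) to the ketone may be slow, so that intermolecular condensation or reversible ketone enolisation with Claisen-type attack on the ester takes over. The fallback sets out from ketal ester 10 and comes back at 14.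
   - Enolate bromination (LDA, then CBr4, THF, −78 °C) gives the α-bromo ester F7.
   - Ketal hydrolysis (1 M HCl, THF) gives the bromo keto ester F8.
   - Intramolecular Reformatsky addition with SmI2 (THF, −78 °C) closes ring B as the 8-hydroxy ester F9.
   - Dehydration (SOCl2, pyridine, 0 °C) and equilibration of any C7 or exocyclic alkene isomers into conjugation (DBU, PhMe, 80 °C) give 14.

3. Step 4. Facial selectivity may be poor if the neopentyl-type CH2 arm is not read as the small group or if the substrate bias opposes the catalyst. The cis alcohol would then put the acetate on the wrong face of C10 in step 5. The fallback sets out from enone 5 and comes back at 6.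
   - Luche reduction (NaBH4, CeCl3·7H2O, MeOH, −78 °C) is run without a chiral reagent; any trans alcohol 6 formed directly is kept.
   - The cis alcohol F10 is separated and inverted by Mitsunobu reaction (4-nitrobenzoic acid, PPh3, DIAD, THF) to the trans 4-nitrobenzoate F11.
   - Methanolysis of F11 (K2CO3, MeOH) gives 6.

Further compounds

F1 | step 17 | (E)-2-{2-[(4aS,8aS)-2,5,5,8a-tetramethyl-3,4,4a,5,6,7,8,8a-octahydronaphthalen-1-yl]ethyl}-3-(trimethylsilyl)prop-2-en-1-ol (silyl trans to CH2OH) | C[Si](C)(C)/C=C(/CO)CCC1=C(C)CC[C@H]2C(C)(C)CCC[C@]12C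
F2 | step 17 | 3-iodo-2-{2-[(4aS,8aS)-2,5,5,8a-tetramethyl-3,4,4a,5,6,7,8,8a-octahydronaphthalen-1-yl]ethyl}prop-2-en-1-ol (iodine trans to CH2OH) | I/C=C(/CO)CCC1=C(C)CC[C@H]2C(C)(C)CCC[C@]12C
F3 | step 17 | 2-{2-[(4aS,8aS)-2,5,5,8a-tetramethyl-3,4,4a,5,6,7,8,8a-octahydronaphthalen-1-yl]ethyl}-5-(trimethylsilyl)pent-2-en-4-yn-1-ol (alkynyl trans to CH2OH) | C[Si](C)(C)C#C/C=C(/CO)CCC1=C(C)CC[C@H]2C(C)(C)CCC[C@]12C
F4 | step 17 | 2-{2-[(4aS,8aS)-2,5,5,8a-tetramethyl-3,4,4a,5,6,7,8,8a-octahydronaphthalen-1-yl]ethyl}pent-2-en-4-yn-1-ol (alkynyl trans to CH2OH) | C#C/C=C(/CO)CCC1=C(C)CC[C@H]2C(C)(C)CCC[C@]12C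
F5 | step 17 | (Z)-3-iodobut-2-enoic acid | C/C(I)=C/C(=O)O
F6 | step 17 | (2Z,6E)-7-(hydroxymethyl)-3-methyl-9-[(4aS,8aS)-2,5,5,8a-tetramethyl-3,4,4a,5,6,7,8,8a-octahydronaphthalen-1-yl]nona-2,6-dien-4-ynoic acid | OC(=O)/C=C(/C)C#C/C=C(/CO)CCC1=C(C)CC[C@H]2C(C)(C)CCC[C@]12C
F7 | step 9 | ethyl 2-bromo-2-[(1S,2S)-1,3,3-trimethyl-2-[2-(2-methyl-1,3-dioxolan-2-yl)ethyl]cyclohexyl]acetate (epimer mixture) | CCOC(=O)C(Br)[C@@]1(C)CCCC(C)(C)[C@@H]1CCC2(C)OCCO2
F8 | step 9 | ethyl 2-bromo-2-[(1S,2S)-1,3,3-trimethyl-2-(3-oxobutyl)cyclohexyl]acetate (epimer mixture) | CCOC(=O)C(Br)[C@@]1(C)CCCC(C)(C)[C@@H]1CCC(C)=O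
F9 | step 9 | ethyl (4aS,8aS)-2-hydroxy-2,5,5,8a-tetramethyldecahydronaphthalene-1-carboxylate (mixture at C1 and C2) | CCOC(=O)C1C(C)(O)CC[C@H]2C(C)(C)CCC[C@]12C
F10 | step 4 | (1R,4S)-3,5,5-trimethyl-4-[2-(2-methyl-1,3-dioxolan-2-yl)ethyl]cyclohex-2-en-1-ol (OH cis to the chain) | CC1(CC[C@@H]2C(C)=C[C@H](O)CC2(C)C)OCCO1
F11 | step 4 | (1S,4S)-3,5,5-trimethyl-4-[2-(2-methyl-1,3-dioxolan-2-yl)ethyl]cyclohex-2-en-1-yl 4-nitrobenzoate | CC1(CC[C@@H]2C(C)=C[C@@H](OC(=O)c3ccc(cc3)[N+](=O)[O-])CC2(C)C)OCCO1
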